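The route rests on disconnecting the C6–C6a bond (furo[3,4-c]furanone numbering), which joins the lactone α-carbon (C6a) to the benzylic ether carbon (C6) of the tetrahydrofuran ring. A trans-4-(hydroxymethyl)-5-aryl-γ-butyrolactone, made by an Evans syn-aldol/lactonisation, carries the second aryl aldehyde as a mixed O-methyl acetal on its primary oxygen. In one operation, silyl triflate and amine turn the lactone into its silyl ketene acetal and the acetal into an oxocarbenium ion; their intramolecular Mukaiyama-type union closes the tetrahydrofuran ring and sets C6a (cis fusion) and C6 (aryl exo). The step exploits the acidity of C6a–H in the lactone ring and the aldehyde oxidation level of C6, flanked by O5 and the guaiacyl ring.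

Key step: step 6

Assumption: (S)-4-benzyl-1,3-oxazolidin-2-one, methyl 4-chloro-4-oxobutanoate, 4-(benzyloxy)-3,5-dimethoxybenzaldehyde and 4-(benzyloxy)-3-methoxybenzaldehyde are taken as commercially available; the mixed acetal is used as both epimers at the acetal carbon, because that centre becomes planar in the key step.

Step 1
Reactants: 1 (S)-4-benzyl-1,3-oxazolidin-2-one; 2 methyl 4-chloro-4-oxobutanoate
Product: 3 methyl 4-[(4S)-4-benzyl-2-oxo-1,3-oxazolidin-3-yl]-4-oxobutanoate
Conditions: n-BuLi, THF, −78 °C; then 2, −78 → 0 °C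
Reagents that add atoms: none
Why: N-acylation of 1 after deprotonation (standard imide formation) should be clean because the acid chloride is far more electrophilic than the methyl ester, and no stereocentre is touched.

Step 2
Reactants: 3 methyl 4-[(4S)-4-benzyl-2-oxo-1,3-oxazolidin-3-yl]-4-oxobutanoate; 4 4-(benzyloxy)-3,5-dimethoxybenzaldehyde
Product: 7 (4S)-4-benzyl-3-{(2S,3S)-2-[4-(benzyloxy)-3,5-dimethoxyphenyl]-5-oxotetrahydrofuran-3-carbonyl}-1,3-oxazolidin-2-one, via dibutylboron enolate 5 (not isolated), via syn-aldol adduct 6 (not isolated)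
Conditions: Bu2BOTf, i-Pr2NEt, CH2Cl2, 0 °C; 4, −78 → 0 °C; H2O2, MeOH, pH 7 buffer; then p-TsOH·H2O (cat.), CH2Cl2, rt
Reagents that add atoms: none
Why: Evans syn-aldol reaction: the (Z)-boron enolate 5, formed at the imide α-carbon, should react through a Zimmerman–Traxler chair on the face opposite the auxiliary benzyl group, setting both new centres (S), and the syn adduct 6 then lactonises onto the methyl ester to the trans-4,5-disubstituted γ-lactone.

Step 3
Reactants: 7 (4S)-4-benzyl-3-{(2S,3S)-2-[4-(benzyloxy)-3,5-dimethoxyphenyl]-5-oxotetrahydrofuran-3-carbonyl}-1,3-oxazolidin-2-one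
Product: 8 (4R,5S)-5-[4-(benzyloxy)-3,5-dimethoxyphenyl]-4-(hydroxymethyl)dihydrofuran-2(3H)-one
Conditions: NaBH4, THF/H2O (4:1), 0 °C → rt
Reagents that add atoms: none
Why: Borohydride reduction of the activated exocyclic imide carbonyl (reductive removal of the auxiliary) should outpace reduction of the γ-lactone, so the acyl group becomes CH2OH with both stereocentres unchanged.

Step 4
Reactants: 9 4-(benzyloxy)-3-methoxybenzaldehyde
Product: 10 1-(benzyloxy)-4-(dimethoxymethyl)-2-methoxybenzene
Conditions: HC(OMe)3, MeOH, p-TsOH·H2O (cat.), rt; Et3N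
Reagents that add atoms: trimethyl orthoformate, COC(OC)OC; methanol (solvent, exchanges into the acetal), CO
Why: Acid-catalysed acetalisation of an aromatic aldehyde should go to completion because the orthoformate consumes the water formed.

Step 5
Reactants: 8 (4R,5S)-5-[4-(benzyloxy)-3,5-dimethoxyphenyl]-4-(hydroxymethyl)dihydrofuran-2(3H)-one; 10 1-(benzyloxy)-4-(dimethoxymethyl)-2-methoxybenzene
Product: 11 (4R,5S)-4-({[4-(benzyloxy)-3-methoxyphenyl](methoxy)methoxy}methyl)-5-[4-(benzyloxy)-3,5-dimethoxyphenyl]dihydrofuran-2(3H)-one (both epimers at the acetal carbon)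
Conditions: 10 (3 equiv), PPTS (cat.), PhMe, 5 Å MS, 40 °C; Et3N
Reagents that add atoms: none
Why: Acid-catalysed transacetalisation should exchange one methoxy group for the primary alcohol when the dimethyl acetal is in excess and methanol is taken up by the sieves; the new acetal centre forms without control and is of no consequence.

Step 6
Reactants: 11 (4R,5S)-4-({[4-(benzyloxy)-3-methoxyphenyl](methoxy)methoxy}methyl)-5-[4-(benzyloxy)-3,5-dimethoxyphenyl]dihydrofuran-2(3H)-one
Product: 14 (3S,3aR,6S,6aS)-3-[4-(benzyloxy)-3,5-dimethoxyphenyl]-6-[4-(benzyloxy)-3-methoxyphenyl]tetrahydro-1H,3H-furo[3,4-c]furan-1-one, via silyl ketene acetal 12 (not isolated), via oxocarbenium triflate 13 (not isolated)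
Conditions: Me3SiOTf (2.5 equiv), i-Pr2NEt (3 equiv), CH2Cl2 (0.01 M), −78 → 0 °C; aq. NaHCO3
Reagents that add atoms: none
Why: Me3SiOTf/i-Pr2NEt should enolise the lactone to silyl ketene acetal 12 and Me3SiOTf then ionises the mixed acetal with loss of MeOSiMe3 to the (E)-oxocarbenium ion 13, whose benzylic carbon is attacked by C6a of the ketene acetal, after which loss of the silyl group returns the lactone carbonyl. The closest known reaction type is the intramolecular Mukaiyama aldol-type addition of a silyl ketene acetal to an acetal-derived oxocarbenium ion. The tetrahydrofuran ring closes in a 5-(enol-exo)-endo-trig mode, endo with respect to the C=O+ bond, which is tolerated for oxocarbenium ions. C6a is controlled by C3a, because the one-atom tether can reach only the face of the ketene acetal that gives the cis-fused bicycle. C6 is controlled by the shape of the forming bicycle: the aryl group of the (E)-oxocarbenium ion should sit on the convex face, away from the silyloxy-bearing carbon of the ketene acetal, so that it ends exo, trans to the lactone carbonyl. The step needs exo over endo selectivity and intramolecular over intermolecular capture; the first is secured by the lactone ring and the configuration at C3a, the second by high dilution and by the reversibility of ionisation at the other acetal oxygen.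

Step 7
Reactants: 14 (3S,3aR,6S,6aS)-3-[4-(benzyloxy)-3,5-dimethoxyphenyl]-6-[4-(benzyloxy)-3-methoxyphenyl]tetrahydro-1H,3H-furo[3,4-c]furan-1-one
Product: 15 (3S,3aR,6S,6aS)-3-(4-hydroxy-3,5-dimethoxyphenyl)-6-(4-hydroxy-3-methoxyphenyl)tetrahydro-1H,3H-furo[3,4-c]furan-1-one
Conditions: H2 (1 atm), 10% Pd/C, EtOAc, rt, stopped after uptake of 2 equiv H2
Reagents that add atoms: none
Why: Catalytic hydrogenolysis should cleave the two phenolic benzyl ethers much faster than the ring benzylic C–O bonds under neutral conditions, so no stereocentre is affected.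

Compound list
1 | (S)-4-benzyl-1,3-oxazolidin-2-one | O=C1N[C@@H](Cc2ccccc2)CO1 | starting material
2 | methyl 4-chloro-4-oxobutanoate | COC(=O)CCC(Cl)=O | starting material
3 | methyl 4-[(4S)-4-benzyl-2-oxo-1,3-oxazolidin-3-yl]-4-oxobutanoate | COC(=O)CCC(=O)N1C(=O)OC[C@@H]1Cc1ccccc1 | intermediate
4 | 4-(benzyloxy)-3,5-dimethoxybenzaldehyde | COc1cc(C=O)cc(OC)c1OCc1ccccc1 | starting material
5 | (Z)-dibutylboron enolate of 3 (not isolated) | CCCCB(CCCC)O/C(=C\CC(=O)OC)N1C(=O)OC[C@@H]1Cc1ccccc1 | intermediate
6 | methyl (3S)-3-{(S)-[4-(benzyloxy)-3,5-dimethoxyphenyl](hydroxy)methyl}-4-[(4S)-4-benzyl-2-oxo-1,3-oxazolidin-3-yl]-4-oxobutanoate (not isolated) | COC(=O)C[C@@H]([C@H](O)c1cc(OC)c(OCc2ccccc2)c(OC)c1)C(=O)N1C(=O)OC[C@@H]1Cc1ccccc1 | intermediate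
7 | (4S)-4-benzyl-3-{(2S,3S)-2-[4-(benzyloxy)-3,5-dimethoxyphenyl]-5-oxotetrahydrofuran-3-carbonyl}-1,3-oxazolidin-2-one | O=C(N1C(=O)OC[C@@H]1Cc1ccccc1)[C@H]1CC(=O)O[C@@H]1c1cc(OC)c(OCc2ccccc2)c(OC)c1 | intermediate
8 | (4R,5S)-5-[4-(benzyloxy)-3,5-dimethoxyphenyl]-4-(hydroxymethyl)dihydrofuran-2(3H)-one | OC[C@H]1CC(=O)O[C@@H]1c1cc(OC)c(OCc2ccccc2)c(OC)c1 | intermediate
9 | 4-(benzyloxy)-3-methoxybenzaldehyde | COc1cc(C=O)ccc1OCc1ccccc1 | starting material
10 | 1-(benzyloxy)-4-(dimethoxymethyl)-2-methoxybenzene | COC(OC)c1ccc(OCc2ccccc2)c(OC)c1 | intermediate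
11 | (4R,5S)-4-({[4-(benzyloxy)-3-methoxyphenyl](methoxy)methoxy}methyl)-5-[4-(benzyloxy)-3,5-dimethoxyphenyl]dihydrofuran-2(3H)-one, both acetal epimers | COC(OC[C@H]1CC(=O)O[C@@H]1c1cc(OC)c(OCc2ccccc2)c(OC)c1)c1ccc(OCc2ccccc2)c(OC)c1 | intermediate
12 | trimethylsilyl ketene acetal of 11, a 2-(trimethylsilyloxy)-4,5-dihydrofuran with C4 and C5 as in 11 (not isolated) | COC(OC[C@H]1C=C(O[Si](C)(C)C)O[C@@H]1c1cc(OC)c(OCc2ccccc2)c(OC)c1)c1ccc(OCc2ccccc2)c(OC)c1 | intermediate
13 | (E)-oxocarbenium triflate from 12 by loss of the methoxy group (not isolated) | COc1cc(/C=[O+]/C[C@H]2C=C(O[Si](C)(C)C)O[C@@H]2c2cc(OC)c(OCc3ccccc3)c(OC)c2)ccc1OCc1ccccc1.[O-]S(=O)(=O)C(F)(F)F | intermediate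
14 | (3S,3aR,6S,6aS)-3-[4-(benzyloxy)-3,5-dimethoxyphenyl]-6-[4-(benzyloxy)-3-methoxyphenyl]tetrahydro-1H,3H-furo[3,4-c]furan-1-one | COc1cc([C@H]2OC[C@H]3[C@@H]2C(=O)O[C@@H]3c2cc(OC)c(OCc4ccccc4)c(OC)c2)ccc1OCc1ccccc1 | intermediate
15 | (3S,3aR,6S,6aS)-3-(4-hydroxy-3,5-dimethoxyphenyl)-6-(4-hydroxy-3-methoxyphenyl)tetrahydro-1H,3H-furo[3,4-c]furan-1-one | COc1cc([C@H]2OC[C@H]3[C@@H]2C(=O)O[C@@H]3c2cc(OC)c(O)c(OC)c2)ccc1O | target

Total step count: 7
Longest linear sequence: 6 (steps 1, 2, 3, 5, 6, 7; step 4 is a one-step side branch)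

Steps most likely to fail

Step 6. The closure may proceed with poor facial selectivity at C6, placing part of the aryl group endo, or the oxocarbenium ion may be captured by a second molecule instead of by its own ketene acetal. The fallback moves the aryl group to the last bond made at C6. Setting out from 8, exchange with trimethyl orthoformate (PPTS, removal of methanol) should give the mixed orthoformate (4R,5S)-5-[4-(benzyloxy)-3,5-dimethoxyphenyl]-4-[(dimethoxymethoxy)methyl]dihydrofuran-2(3H)-one F1. Me3SiOTf/i-Pr2NEt should close F1, by addition of the silyl ketene acetal to a dialkoxycarbenium ion, to the cis-fused bicyclic methyl acetal (3S,3aR,6aS)-3-[4-(benzyloxy)-3,5-dimethoxyphenyl]-6-methoxytetrahydro-1H,3H-furo[3,4-c]furan-1-one F2, whose configuration at C6 does not matter. BF3·OEt2 in MeCN then ionises F2 to the bicyclic oxocarbenium ion, which is arylated at the ipso carbon by potassium [4-(benzyloxy)-3-methoxyphenyl]trifluoroborate F3 (from the commercial boronic acid and KHF2). Attack on the convex face should leave the aryl group exo and give 14, where the route is rejoined.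

Step 5. The transacetalisation may stall at equilibrium, run on to the symmetrical acetal that holds two lactone units, or the electron-rich mixed acetal may hydrolyse during isolation. The fallback builds the same compound by ether formation and benzylic oxidation. Setting out from 8, acid-catalysed alkylation (CSA cat., CH2Cl2) with 4-(benzyloxy)-3-methoxybenzyl 2,2,2-trichloroacetimidate F4 (from commercial 4-(benzyloxy)-3-methoxybenzyl alcohol, Cl3CCN and DBU) should give the benzyl ether (4R,5S)-4-({[4-(benzyloxy)-3-methoxybenzyl]oxy}methyl)-5-[4-(benzyloxy)-3,5-dimethoxyphenyl]dihydrofuran-2(3H)-one F5. DDQ in CH2Cl2/MeOH over 4 Å MS should oxidise the dialkoxybenzylic C–H bond of F5 to the oxocarbenium ion, which methanol traps to give 11, where the route is rejoined.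

Step 7. Hydrogenolysis may run on after loss of the benzyl groups and cleave the benzylic C3–O2 bond of the lactone or the C6–O5 bond of the ether. The fallback sets out from 14 and removes the benzyl groups without hydrogen: BCl3 with pentamethylbenzene as cation scavenger in CH2Cl2 at −78 °C should dealkylate both aryl benzyl ethers and give 15 directly. This fallback makes no new compound (F0).

Further compounds
F1 | step 6 | (4R,5S)-5-[4-(benzyloxy)-3,5-dimethoxyphenyl]-4-[(dimethoxymethoxy)methyl]dihydrofuran-2(3H)-one | COC(OC)OC[C@H]1CC(=O)O[C@@H]1c1cc(OC)c(OCc2ccccc2)c(OC)c1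
F2 | step 6 | (3S,3aR,6aS)-3-[4-(benzyloxy)-3,5-dimethoxyphenyl]-6-methoxytetrahydro-1H,3H-furo[3,4-c]furan-1-one, both epimers at C6 | COC1OC[C@H]2[C@@H]1C(=O)O[C@@H]2c1cc(OC)c(OCc2ccccc2)c(OC)c1
F3 | step 6 | potassium [4-(benzyloxy)-3-methoxyphenyl]trifluoroborate | [K+].F[B-](F)(F)c1ccc(OCc2ccccc2)c(OC)c1
F4 | step 5 | 4-(benzyloxy)-3-methoxybenzyl 2,2,2-trichloroacetimidate | COc1cc(COC(=N)C(Cl)(Cl)Cl)ccc1OCc1ccccc1
F5 | step 5 | (4R,5S)-4-({[4-(benzyloxy)-3-methoxybenzyl]oxy}methyl)-5-[4-(benzyloxy)-3,5-dimethoxyphenyl]dihydrofuran-2(3H)-one | COc1cc(COC[C@H]2CC(=O)O[C@@H]2c2cc(OC)c(OCc3ccccc3)c(OC)c2)ccc1OCc1ccccc1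
F0 | step 7 | none | none
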